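**Retrosynthetic overview**
1. The target comes from the fully protected (3S)-isoflavanone by one-pot removal of the 7-O-benzyl group and the catechol isopropylidene ketal.
2. The C3–C1′ bond and the C3 stereocentre come from a visible-light radical 1,2-aryl shift (C4→C3, loss of HBr) in a (3R,4R)-3-bromo-4-aryl-chroman-4-ol.
3. The bromohydrin comes from anti-selective addition of the B-ring aryl-cerium to (R)-7-benzyloxy-3-bromochroman-4-one; its C–Br centre derives from methyl (S)-glycidate (phenol opening, Appel inversion, saponification, Friedel–Crafts closure).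
4. The B-ring arene comes from 2,2-dimethyl-1,3-benzodioxol-4-ol by O-prenylation, aromatic Claisen rearrangement and O-methylation, and is metalated by directed ortho-lithiation.
5. Ring order: rings A and B are bought; ring C is closed in the Friedel–Crafts step before the B ring is attached.

Assumption: the SMILES is read as the (3S)-isoflavanone, and 2,2-dimethyl-1,3-benzodioxol-4-ol, 3-(benzyloxy)phenol and methyl (S)-glycidate are taken as commercial.

**Step 1**
Reactants: 1 2,2-dimethyl-1,3-benzodioxol-4-ol; 2 prenyl bromide (1-bromo-3-methylbut-2-ene)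
Product: 3 2,2-dimethyl-4-[(3-methylbut-2-en-1-yl)oxy]-1,3-benzodioxole
Conditions: K2CO3, acetone, reflux
Reagents that add atoms: none
Why: Williamson O-alkylation of the only free phenol with a primary allylic bromide.

**Step 2**
Reactants: 3 2,2-dimethyl-4-[(3-methylbut-2-en-1-yl)oxy]-1,3-benzodioxole
Product: 4 2,2-dimethyl-5-(2-methylbut-3-en-2-yl)-1,3-benzodioxol-4-ol
Conditions: PhNEt2, 190 °C, Ar
Reagents that add atoms: none
Why: Aromatic Claisen [3,3] rearrangement delivers the inverted allyl unit (1,1-dimethylallyl) to C5, the only free ortho position (the other is the oxygen-bearing ring-fusion carbon), and the basic solvent suppresses acid-type cyclisation of the product.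

**Step 3**
Reactants: 4 2,2-dimethyl-5-(2-methylbut-3-en-2-yl)-1,3-benzodioxol-4-ol
Product: 5 4-methoxy-2,2-dimethyl-5-(2-methylbut-3-en-2-yl)-1,3-benzodioxole
Conditions: MeI, K2CO3, DMF, rt
Reagents that add atoms: iodomethane, CI
Why: Williamson O-methylation of the hindered phenol with a small, reactive electrophile.

**Step 4**
Reactants: 6 3-(benzyloxy)phenol; 7 methyl (2S)-oxirane-2-carboxylate (methyl (S)-glycidate)
Product: 8 methyl (2S)-3-[3-(benzyloxy)phenoxy]-2-hydroxypropanoate
Conditions: CsF (0.2 equiv), DMF, 50 °C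
Reagents that add atoms: none
Why: Phenoxide SN2 opening of the glycidate at the unsubstituted C3, so the bought C2 stereocentre is untouched and stays (S).

**Step 5**
Reactants: 8 methyl (2S)-3-[3-(benzyloxy)phenoxy]-2-hydroxypropanoate
Product: 9 methyl (2R)-3-[3-(benzyloxy)phenoxy]-2-bromopropanoate
Conditions: CBr4, PPh3, CH2Cl2, −20 → 0 °C
Reagents that add atoms: carbon tetrabromide, BrC(Br)(Br)Br
Why: Appel reaction; bromide displaces the oxyphosphonium by SN2 with inversion, turning the bought (S) C–O centre into the (R) C–Br centre.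

**Step 6**
Reactants: 9 methyl (2R)-3-[3-(benzyloxy)phenoxy]-2-bromopropanoate
Product: 10 (2R)-3-[3-(benzyloxy)phenoxy]-2-bromopropanoic acid
Conditions: LiOH·H2O (1.1 equiv), THF/H2O, 0 °C, 30 min; then 1 M HCl to pH 2
Reagents that add atoms: lithium hydroxide, [Li+].[OH-]
Why: Saponification of the activated α-bromo ester is fast at 0 °C and takes place at the acyl carbon, so the C–Br centre is not touched.

**Step 7**
Reactants: 10 (2R)-3-[3-(benzyloxy)phenoxy]-2-bromopropanoic acid
Product: 12 (3R)-7-(benzyloxy)-3-bromochroman-4-one, via acid chloride 11 (not isolated)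
Conditions: (COCl)2, DMF (cat.), CH2Cl2, 0 °C → rt; concentrate; HFIP, rt
Reagents that add atoms: oxalyl chloride, O=C(Cl)C(=O)Cl (supplies the chlorine of 11 only)
Why: Lewis-acid-free, HFIP-promoted intramolecular Friedel–Crafts acylation closes ring C at the position para to OBn and ortho to the ether oxygen; with no base or metal halide present the α-bromo centre and the benzyl ether survive.

**Step 8**
Reactants: 5 4-methoxy-2,2-dimethyl-5-(2-methylbut-3-en-2-yl)-1,3-benzodioxole; 12 (3R)-7-(benzyloxy)-3-bromochroman-4-one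
Product: 15 (3R,4R)-7-(benzyloxy)-3-bromo-4-[7-methoxy-2,2-dimethyl-6-(2-methylbut-3-en-2-yl)-1,3-benzodioxol-4-yl]chroman-4-ol, via aryllithium 13 (not isolated), via arylcerium dichloride 14 (not isolated)
Conditions: 5, s-BuLi, TMEDA, THF, −78 → −40 °C; CeCl3, −78 °C; then 12, THF, −78 °C; sat. NH4Cl at −78 °C; fast column on Et3N-deactivated silica, use at once
Reagents that add atoms: sec-butyllithium, CCC(C)[Li] (lithium of 13 only); cerium(III) chloride, Cl[Ce](Cl)Cl (cerium and chlorine of 14 only)
Why: Directed ortho-lithiation next to the dioxole oxygen, then 1,2-addition of the non-basic organocerium to the ketone anti to the pseudo-axial C–Br bond (Cornforth/Felkin–Anh polar model), which puts the aryl trans to bromine and sets C4 as (R) under control of the C3 centre, without enolisation or Br–metal exchange.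

**Step 9**
Reactants: 15 (3R,4R)-7-(benzyloxy)-3-bromo-4-[7-methoxy-2,2-dimethyl-6-(2-methylbut-3-en-2-yl)-1,3-benzodioxol-4-yl]chroman-4-ol
Product: 16 (3S)-7-(benzyloxy)-3-[7-methoxy-2,2-dimethyl-6-(2-methylbut-3-en-2-yl)-1,3-benzodioxol-4-yl]chroman-4-one
Conditions: Pd(PPh3)4 (5 mol %), Xantphos (6 mol %), KHCO3 (2 equiv), degassed PhH, 450 nm LEDs, 20 °C
Reagents that add atoms: none
Why: Proposed new method: photoexcited Pd(0)/Xantphos transfers an electron to the unactivated secondary C–Br bond (as in visible-light Pd radical Heck chemistry) to give the C3 radical, the C4 aryl then shifts suprafacially through a spiro[2.5]octadienyl radical (neophyl-type 1,2-aryl migration, closest known in the radical semipinacol of α,α-diaryl allylic alcohols) and so lands on the C3 face it occupied at C4, anti to the departed bromine, giving (3S), and the ketyl radical is oxidised by Pd(I)Br to the ketone while KHCO3 takes up HBr, making the cycle redox-neutral; what is new is the dehalogenative entry from a bromohydrin and the C3→C4→C3 chirality relay with no chiral catalyst.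

**Step 10**
Reactants: 16 (3S)-7-(benzyloxy)-3-[7-methoxy-2,2-dimethyl-6-(2-methylbut-3-en-2-yl)-1,3-benzodioxol-4-yl]chroman-4-one
Product: 17 (3S)-3-[2,3-dihydroxy-4-methoxy-5-(2-methylbut-3-en-2-yl)phenyl]-7-hydroxychroman-4-one (target)
Conditions: BCl3 (6 equiv), pentamethylbenzene (5 equiv), CH2Cl2, −78 → 0 °C; MeOH, then pH 6 buffer
Reagents that add atoms: none
Why: Lewis-acid dealkylation with a cation scavenger cleaves the aryl benzyl ether and the catechol isopropylidene ketal at low temperature under non-basic conditions, so the base-labile C3–H centre, the aryl methyl ether (no ortho carbonyl) and the 1,1-dimethylallyl group are kept.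

**Compound list**
1 | 2,2-dimethyl-1,3-benzodioxol-4-ol | CC1(C)Oc2cccc(O)c2O1 | starting material
2 | prenyl bromide (1-bromo-3-methylbut-2-ene) | CC(C)=CCBr | starting material
3 | 2,2-dimethyl-4-[(3-methylbut-2-en-1-yl)oxy]-1,3-benzodioxole | CC(C)=CCOc1cccc2OC(C)(C)Oc12 | intermediate
4 | 2,2-dimethyl-5-(2-methylbut-3-en-2-yl)-1,3-benzodioxol-4-ol | C=CC(C)(C)c1ccc2OC(C)(C)Oc2c1O | intermediate
5 | 4-methoxy-2,2-dimethyl-5-(2-methylbut-3-en-2-yl)-1,3-benzodioxole | C=CC(C)(C)c1ccc2OC(C)(C)Oc2c1OC | intermediate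
6 | 3-(benzyloxy)phenol | Oc1cccc(OCc2ccccc2)c1 | starting material
7 | methyl (2S)-oxirane-2-carboxylate | COC(=O)[C@@H]1CO1 | starting material
8 | methyl (2S)-3-[3-(benzyloxy)phenoxy]-2-hydroxypropanoate | COC(=O)[C@@H](O)COc1cccc(OCc2ccccc2)c1 | intermediate
9 | methyl (2R)-3-[3-(benzyloxy)phenoxy]-2-bromopropanoate | COC(=O)[C@H](Br)COc1cccc(OCc2ccccc2)c1 | intermediate
10 | (2R)-3-[3-(benzyloxy)phenoxy]-2-bromopropanoic acid | OC(=O)[C@H](Br)COc1cccc(OCc2ccccc2)c1 | intermediate
11 | (2R)-3-[3-(benzyloxy)phenoxy]-2-bromopropanoyl chloride | ClC(=O)[C@H](Br)COc1cccc(OCc2ccccc2)c1 | intermediate (not isolated)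
12 | (3R)-7-(benzyloxy)-3-bromochroman-4-one | Br[C@@H]1COc2cc(OCc3ccccc3)ccc2C1=O | intermediate
13 | [7-methoxy-2,2-dimethyl-6-(2-methylbut-3-en-2-yl)-1,3-benzodioxol-4-yl]lithium | [Li]c1cc(C(C)(C)C=C)c(OC)c2OC(C)(C)Oc12 | intermediate (not isolated)
14 | dichloro[7-methoxy-2,2-dimethyl-6-(2-methylbut-3-en-2-yl)-1,3-benzodioxol-4-yl]cerium | Cl[Ce](Cl)c1cc(C(C)(C)C=C)c(OC)c2OC(C)(C)Oc12 | intermediate (not isolated)
15 | (3R,4R)-7-(benzyloxy)-3-bromo-4-[7-methoxy-2,2-dimethyl-6-(2-methylbut-3-en-2-yl)-1,3-benzodioxol-4-yl]chroman-4-ol | Br[C@@H]1COc2cc(OCc3ccccc3)ccc2[C@@]1(O)c1cc(C(C)(C)C=C)c(OC)c2OC(C)(C)Oc12 | intermediate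
16 | (3S)-7-(benzyloxy)-3-[7-methoxy-2,2-dimethyl-6-(2-methylbut-3-en-2-yl)-1,3-benzodioxol-4-yl]chroman-4-one | C=CC(C)(C)c1cc([C@H]2COc3cc(OCc4ccccc4)ccc3C2=O)c2OC(C)(C)Oc2c1OC | intermediate
17 | (3S)-3-[2,3-dihydroxy-4-methoxy-5-(2-methylbut-3-en-2-yl)phenyl]-7-hydroxychroman-4-one | C=CC(C)(C)c1cc([C@H]2COc3cc(O)ccc3C2=O)c(O)c(O)c1OC | target

**Step count**
Total: 10 steps. Longest linear sequence: 7 steps (steps 4–10, from 6 and 7).

**Three steps most likely to fail**

Step 9 (the proposed photochemical aryl shift). The C3 radical may be reduced by hydrogen-atom transfer, fragment at the C2–O1 bond or be captured by palladium before the aryl migrates. Fallback with known chemistry: the ionic, silver(I)-promoted semipinacol rearrangement of the same bromohydrin (AgOTf, 2,6-di-tert-butylpyridine, CH2Cl2, −40 → 0 °C). Silver takes the bromide while the antiperiplanar C4 aryl migrates with inversion at C3 and the carbinol becomes the ketone, as in the stereospecific pinacol-type route to α-aryl ketones from lactate-derived β-leaving-group alcohols. It sets out from 15 and comes back at 16 with the same (3S) configuration; it makes no new compound and gives up the light-driven bond formation.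

Step 8 (organocerium addition to the α-bromo ketone). Ketone 12 can racemise or enolise, and carbinol 15 ionises easily, which would erode the C4 configuration and hence the final ee. Fallback: move to the more robust chloro series and the classical halohydrin rearrangement. It sets out from 8: SOCl2/pyridine (inversion) gives methyl (2R)-3-[3-(benzyloxy)phenoxy]-2-chloropropanoate F1; LiOH at 0 °C gives (2R)-3-[3-(benzyloxy)phenoxy]-2-chloropropanoic acid F2; oxalyl chloride gives (2R)-3-[3-(benzyloxy)phenoxy]-2-chloropropanoyl chloride F3, which is not isolated and cyclises in HFIP to (3R)-7-(benzyloxy)-3-chlorochroman-4-one F4. Aryl-cerium 14 adds anti to chlorine to give (3R,4R)-7-(benzyloxy)-3-chloro-4-[7-methoxy-2,2-dimethyl-6-(2-methylbut-3-en-2-yl)-1,3-benzodioxol-4-yl]chroman-4-ol F5. As its bromomagnesium alkoxide (EtMgBr, toluene, 60 °C) F5 undergoes the Tiffeneau-type halohydrin rearrangement with antiperiplanar aryl shift and inversion, and the sequence comes back to the route at 16.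

Step 10 (global deprotection). BCl3 at 0 °C may attack the 4′-methoxy group next to the freed catechol, add HCl to the terminal alkene or erode C3. Fallback: change the protecting-group plan so that the endgame needs only aqueous Brønsted acid. It sets out from 12: BCl3/pentamethylbenzene at −78 °C on this robust ketone gives (3R)-3-bromo-7-hydroxychroman-4-one F6, and MOMCl/i-Pr2NEt at 0 °C gives (3R)-3-bromo-7-(methoxymethoxy)chroman-4-one F7. Addition of 14 as in step 8 gives (3R,4R)-3-bromo-4-[7-methoxy-2,2-dimethyl-6-(2-methylbut-3-en-2-yl)-1,3-benzodioxol-4-yl]-7-(methoxymethoxy)chroman-4-ol F8. The step 9 conditions give (3S)-3-[7-methoxy-2,2-dimethyl-6-(2-methylbut-3-en-2-yl)-1,3-benzodioxol-4-yl]-7-(methoxymethoxy)chroman-4-one F9. TFA/H2O (9:1, 0 °C) then removes the MOM group and the acetonide together, and the sequence comes back to the route at 17.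

**Further compounds**
F1 | step 8 | methyl (2R)-3-[3-(benzyloxy)phenoxy]-2-chloropropanoate | COC(=O)[C@H](Cl)COc1cccc(OCc2ccccc2)c1
F2 | step 8 | (2R)-3-[3-(benzyloxy)phenoxy]-2-chloropropanoic acid | OC(=O)[C@H](Cl)COc1cccc(OCc2ccccc2)c1
F3 | step 8 | (2R)-3-[3-(benzyloxy)phenoxy]-2-chloropropanoyl chloride | ClC(=O)[C@H](Cl)COc1cccc(OCc2ccccc2)c1
F4 | step 8 | (3R)-7-(benzyloxy)-3-chlorochroman-4-one | Cl[C@@H]1COc2cc(OCc3ccccc3)ccc2C1=O
F5 | step 8 | (3R,4R)-7-(benzyloxy)-3-chloro-4-[7-methoxy-2,2-dimethyl-6-(2-methylbut-3-en-2-yl)-1,3-benzodioxol-4-yl]chroman-4-ol | Cl[C@@H]1COc2cc(OCc3ccccc3)ccc2[C@@]1(O)c1cc(C(C)(C)C=C)c(OC)c2OC(C)(C)Oc12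
F0 | step 9 | none | none
F6 | step 10 | (3R)-3-bromo-7-hydroxychroman-4-one | Br[C@@H]1COc2cc(O)ccc2C1=O
F7 | step 10 | (3R)-3-bromo-7-(methoxymethoxy)chroman-4-one | Br[C@@H]1COc2cc(OCOC)ccc2C1=O
F8 | step 10 | (3R,4R)-3-bromo-4-[7-methoxy-2,2-dimethyl-6-(2-methylbut-3-en-2-yl)-1,3-benzodioxol-4-yl]-7-(methoxymethoxy)chroman-4-ol | Br[C@@H]1COc2cc(OCOC)ccc2[C@@]1(O)c1cc(C(C)(C)C=C)c(OC)c2OC(C)(C)Oc12
F9 | step 10 | (3S)-3-[7-methoxy-2,2-dimethyl-6-(2-methylbut-3-en-2-yl)-1,3-benzodioxol-4-yl]-7-(methoxymethoxy)chroman-4-one | C=CC(C)(C)c1cc([C@H]2COc3cc(OCOC)ccc3C2=O)c2OC(C)(C)Oc2c1OC
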